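**Assumption:** the target's enol (C4–OH/C2=O) is one of two rapidly equilibrating tautomers of the C2/C4 dione, and the route delivers that pair. Ring numbering: C1 acyl-bearing bridgehead, C2, C3, C4, C5 prenylated bridgehead, C6, C7, C8 (CMe2), C9 bridging C=O; prenyl = 3-methylbut-2-en-1-yl.

## Retrosynthetic overview

1. Last C–C bond: C1–C(acyl), by palladium-catalysed coupling of a bridgehead zinc reagent (from C1–H metalation of the protected core) with S-ethyl (R)-2-methylbutanethioate (fragment C); then global deprotection.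
2. C3 side chain: reductive alkylation of the bicyclic trione with 3-methyl-3-(triethylsilyloxy)butanal (fragment B), then O-methylation.
3. Bicyclic trione: Effenberger annulation of malonyl dichloride onto the silyl enol ether of a 3,3-dimethyl-4,6-diprenylcyclohexanone (fragment A); C7 directs C1 and C5.
4. Fragment A: organocatalytic Michael/aldol annulation (sets C7), two copper-catalysed methyl additions (the first followed by palladium-catalysed dehydrogenation) and α'-prenylation.
5. Ring order: the cyclohexanone ring (C1, C5–C9) first, then the C2–C3–C4 bridge closes the second ring.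

## Route

**Step 1**
Reactants: 1 2-methylbut-3-en-2-ol; 2 ethyl vinyl ether
Product: 4 5-methylhex-4-enal, via allyl vinyl ether 3 (not isolated)
Conditions: 2 (4 equiv), H3PO4 (1 mol %), sealed vessel, 150 °C, 2 h; distil
Reagents that add atoms: none
Why: Acid-catalysed vinyl ether exchange gives the allyl vinyl ether, which undergoes Claisen ([3,3]-sigmatropic, Saucy–Marbet type) rearrangement to the γ,δ-unsaturated aldehyde; no stereocentre is formed.

**Step 2**
Reactants: 4 5-methylhex-4-enal; 5 but-3-en-2-one (methyl vinyl ketone)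
Product: 7 (4S)-4-(3-methylbut-2-en-1-yl)cyclohex-2-en-1-one, via keto aldehyde 6 (not isolated)
Conditions: (S)-2-[diphenyl(trimethylsilyloxy)methyl]pyrrolidine (5 mol %), ethyl 3,4-dihydroxybenzoate (20 mol %), neat, 4 °C, 36 h; then i-PrOH, LiOH (0.3 equiv), rt
Reagents that add atoms: none
Why: Enamine-catalysed Michael addition (Si-face attack on the E-enamine of the (S)-catalyst gives the 2S aldehyde, which is the C7 stereocentre) followed by intramolecular aldol condensation (organocatalytic Robinson-type annulation) under conditions that do not epimerise the γ-centre.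

**Step 3**
Reactants: 7 (4S)-4-(3-methylbut-2-en-1-yl)cyclohex-2-en-1-one
Product: 10 (4S)-3-methyl-4-(3-methylbut-2-en-1-yl)cyclohex-2-en-1-one, via bromomagnesium enolate 8 (not isolated), via chlorozinc enolate 9 (not isolated)
Conditions: MeMgBr (1.2 equiv), CuBr·SMe2 (10 mol %), THF, −40 °C; ZnCl2 (1.2 equiv), 0 °C; then [Pd(C3H5)Cl]2 (2.5 mol %), diethyl allyl phosphate (1.2 equiv), 60 °C
Reagents that add atoms: methylmagnesium bromide C[Mg]Br
Why: Copper-catalysed conjugate addition gives a regiodefined enolate which, after Mg-to-Zn exchange, undergoes allyl-palladium-catalysed α,β-dehydrogenation (Newhouse-type, same outcome as a Saegusa–Ito oxidation) to return the enone carrying the first C8 methyl; C7 is untouched.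

**Step 4**
Reactants: 10 (4S)-3-methyl-4-(3-methylbut-2-en-1-yl)cyclohex-2-en-1-one; 11 1-bromo-3-methylbut-2-ene (prenyl bromide)
Product: 13 (4R,6RS)-3-methyl-4,6-bis(3-methylbut-2-en-1-yl)cyclohex-2-en-1-one, via lithium dienolate 12 (not isolated)
Conditions: LiN(i-Pr)2 (1.05 equiv), THF, −78 °C; 11 (1.5 equiv), DMPU, −78 → −30 °C
Reagents that add atoms: none
Why: Kinetic α'-deprotonation gives the cross-conjugated enolate, which is alkylated by the allylic bromide (SN2 enolate alkylation); the new centre (future C5) forms as a mixture that converges in step 7, and the CIP descriptor at C4 changes only because priorities change.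

**Step 5**
Reactants: 13 (4R,6RS)-3-methyl-4,6-bis(3-methylbut-2-en-1-yl)cyclohex-2-en-1-one
Product: 14 {[(4R,6RS)-3,3-dimethyl-4,6-bis(3-methylbut-2-en-1-yl)cyclohex-1-en-1-yl]oxy}trimethylsilane
Conditions: MeMgBr (1.5 equiv), CuBr·SMe2 (10 mol %), Me3SiCl (2 equiv), DMPU, THF, −78 → −30 °C; Et3N, pentane, cold aq NaHCO3; used crude
Reagents that add atoms: methylmagnesium bromide C[Mg]Br; chlorotrimethylsilane C[Si](C)(C)Cl
Why: Silyl-chloride-accelerated copper-catalysed conjugate addition (Kharasch/Kuwajima type) builds the C8 gem-dimethyl carbon and traps the enolate regiospecifically as the C9=C1 silyl enol ether; no new stereocentre.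

**Step 6**
Reactants: 15 propanedioic acid (malonic acid)
Product: 16 propanedioyl dichloride (malonyl dichloride)
Conditions: SOCl2 (3 equiv), neat, 50 °C, 3 d; distil at reduced pressure
Reagents that add atoms: thionyl chloride O=S(Cl)Cl
Why: Standard acid chloride formation; the reagent is made fresh because the annulation in step 7 is sensitive to its quality.

**Step 7**
Reactants: 14 silyl enol ether; 16 malonyl dichloride
Product: 17 (1R,5S,7R)-4-hydroxy-8,8-dimethyl-5,7-bis(3-methylbut-2-en-1-yl)bicyclo[3.3.1]non-3-ene-2,9-dione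
Conditions: 16 (1.5 equiv), Et2O, −20 °C → rt, 20 h; then KOH, BnEt3NCl, H2O, rt; HCl to pH 2
Reagents that add atoms: none
Why: Effenberger cyclisation, that is C-acylation at C1 of the silyl enol ether and then intramolecular C-acylation at C5 through its enol (so the C5 mixture converges); the three-carbon bridge must span the ring diaxially and forms on the face anti to the C7 prenyl group (prenyl equatorial in the chair), which sets C1 and C5 relative to C7.

**Step 8**
Reactants: 1 2-methylbut-3-en-2-ol
Product: 18 triethyl[(2-methylbut-3-en-2-yl)oxy]silane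
Conditions: Et3SiOTf (1.2 equiv), 2,6-lutidine (1.5 equiv), CH2Cl2, −78 → 0 °C
Reagents that add atoms: triethylsilyl trifluoromethanesulfonate CC[Si](CC)(CC)OS(=O)(=O)C(F)(F)F
Why: Silyl triflate silylation of a hindered tertiary alcohol; the ether survives all later basic and organometallic steps.

**Step 9**
Reactants: 18 triethyl[(2-methylbut-3-en-2-yl)oxy]silane
Product: 20 3-methyl-3-[(triethylsilyl)oxy]butan-1-ol, via B-alkyl-9-BBN borane 19 (not isolated)
Conditions: 9-BBN (1.2 equiv), THF, 0 °C → rt; then NaOH (3 M), H2O2 (30 %), 0 °C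
Reagents that add atoms: hydrogen peroxide OO
Why: Anti-Markovnikov hydroboration of the monosubstituted alkene followed by oxidation of the C–B bond (Brown hydroboration–oxidation).

**Step 10**
Reactants: 20 3-methyl-3-[(triethylsilyl)oxy]butan-1-ol
Product: 21 3-methyl-3-[(triethylsilyl)oxy]butanal
Conditions: PhI(OAc)2 (1.1 equiv), TEMPO (10 mol %), CH2Cl2, rt
Reagents that add atoms: none
Why: Nitroxyl-catalysed oxidation of the primary alcohol stops at the aldehyde and leaves the tertiary silyl ether intact.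

**Step 11**
Reactants: 17 bicyclic trione (enol); 21 3-methyl-3-[(triethylsilyl)oxy]butanal
Product: 23 (1R,5S,7R)-4-hydroxy-8,8-dimethyl-5,7-bis(3-methylbut-2-en-1-yl)-3-{3-methyl-3-[(triethylsilyl)oxy]butyl}bicyclo[3.3.1]non-3-ene-2,9-dione, via alkylidene trione 22 (not isolated)
Conditions: Hantzsch ester (1.1 equiv), L-proline (10 mol %), CH2Cl2, rt
Reagents that add atoms: none
Why: Three-component reductive alkylation (Knoevenagel condensation at C3, then transfer hydrogenation of the alkylidene dione by the dihydropyridine, Ramachary type) gives exclusive C-alkylation of the cyclic 1,3-dione; prenyl alkenes and stereocentres are untouched.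

**Step 12**
Reactants: 23 C3-alkylated trione (enol)
Product: 24 (1R,5S,7R)-4-methoxy-8,8-dimethyl-5,7-bis(3-methylbut-2-en-1-yl)-3-{3-methyl-3-[(triethylsilyl)oxy]butyl}bicyclo[3.3.1]non-3-ene-2,9-dione
Conditions: Me3SiCHN2 (1.5 equiv), MeOH/toluene 1:4, 0 °C; SiO2 chromatography
Reagents that add atoms: (trimethylsilyl)diazomethane C[Si](C)(C)C=[N+]=[N-]
Why: O-methylation of the vinylogous acid occurs at either enol oxygen and the 4-methoxy isomer 24 is the one isolated, because it leaves C1–H flanked by the C2 and C9 carbonyls; the 4-methoxy isomer may well be the minor one, and material methylated at the other oxygen is returned to 23 with LiOH.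

**Step 13**
Reactants: 25 (2E)-2-methylbut-2-enoic acid (tiglic acid)
Product: 26 (2R)-2-methylbutanoic acid
Conditions: H2 (1.5 atm), Ru(OAc)2[(R)-H8-BINAP] (0.5 mol %), MeOH, 15 °C
Reagents that add atoms: none
Why: Carboxylate-directed asymmetric hydrogenation (Noyori/Takaya type) sets the acyl α-stereocentre; the (R)-ligand is expected to give the (R)-acid in about 97 % ee, and this sense of induction (recalled from the tiglic acid precedent) should be confirmed by optical rotation.

**Step 14**
Reactants: 26 (2R)-2-methylbutanoic acid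
Product: 27 S-ethyl (2R)-2-methylbutanethioate
Conditions: EtSH (1.5 equiv), DCC (1.1 equiv), DMAP (5 mol %), CH2Cl2, 0 °C → rt
Reagents that add atoms: ethanethiol CCS
Why: Steglich-type thioesterification at low temperature, which should not racemise a simple α-alkyl acid.

**Step 15**
Reactants: 24 4-methoxy vinylogous ester; 27 S-ethyl (2R)-2-methylbutanethioate
Product: 30 (1S,5S,7R)-4-methoxy-8,8-dimethyl-1-[(2R)-2-methylbutanoyl]-5,7-bis(3-methylbut-2-en-1-yl)-3-{3-methyl-3-[(triethylsilyl)oxy]butyl}bicyclo[3.3.1]non-3-ene-2,9-dione, via bridgehead lithium compound 28 (not isolated), via bridgehead chlorozinc compound 29 (not isolated)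
Conditions: lithium 2,2,6,6-tetramethylpiperidide (1.05 equiv), THF, −78 °C, 30 min; ZnCl2 (1.2 equiv), −78 → 0 °C; then 27 (1.5 equiv), Pd2(dba)3 (5 mol %), P(2-furyl)3 (20 mol %), THF/toluene, 40 °C
Reagents that add atoms: none
Why: Proposed new method: bridgehead C–H zincation followed by palladium-catalysed acylative cross-coupling, in which the lithium amide removes the only acidified C–H (C1, α' to the vinylogous-ester carbonyl and α to the C9 ketone, with C3 and C5 blocked), Li-to-Zn exchange gives a configurationally locked C-zinc reagent that cannot become an O-enolate and has no β-hydrogen, zerovalent palladium inserts into the C(O)–S bond of 27, and transmetalation with reductive elimination forms the C1–C(O) bond with retention at the cage carbon and no strong base in contact with the acyl α-centre; the closest known reactions are the Fukuyama thioester–organozinc ketone synthesis, Negishi couplings of 1-adamantylzinc reagents and the stoichiometric bridgehead-lithium acylations of related vinylogous esters.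

**Step 16**
Reactants: 30 protected acyl compound
Product: 32 (1S,5S,7R)-4-hydroxy-3-(3-hydroxy-3-methylbutyl)-8,8-dimethyl-1-[(2R)-2-methylbutanoyl]-5,7-bis(3-methylbut-2-en-1-yl)bicyclo[3.3.1]non-3-ene-2,9-dione (CNP0326306.1), via lithium enolate 31 (not isolated)
Conditions: LiCl (5 equiv), DMSO, 120 °C, 1 h; cool; then THF, AcOH (3 equiv), Bu4NF (2 equiv), rt → 40 °C
Reagents that add atoms: none
Why: Chloride SN2 demethylation of the vinylogous methyl ester (Krapcho-type), then buffered fluoride cleavage of the tertiary silyl ether; neither condition is basic enough to epimerise the acyl α-centre and no ring stereocentre is involved.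

## Compound list

1 | 2-methylbut-3-en-2-ol | C=CC(C)(C)O | starting material
2 | ethyl vinyl ether | C=COCC | starting material
3 | 3-(ethenyloxy)-3-methylbut-1-ene (allyl vinyl ether, not isolated) | C=CC(C)(C)OC=C | intermediate
4 | 5-methylhex-4-enal | CC(C)=CCCC=O | intermediate
5 | but-3-en-2-one | CC(=O)C=C | starting material
6 | (2S)-2-(3-methylbut-2-en-1-yl)-5-oxohexanal (not isolated) | O=C[C@H](CC=C(C)C)CCC(C)=O | intermediate
7 | (4S)-4-(3-methylbut-2-en-1-yl)cyclohex-2-en-1-one | O=C1C=C[C@H](CC=C(C)C)CC1 | intermediate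
8 | bromomagnesium enolate of (4S)-3-methyl-4-(3-methylbut-2-en-1-yl)cyclohexanone, O–C1=C2, 3,4-trans major (not isolated) | Br[Mg]OC1=CC(C)[C@H](CC=C(C)C)CC1 | intermediate
9 | chlorozinc enolate of the same ketone (not isolated) | Cl[Zn]OC1=CC(C)[C@H](CC=C(C)C)CC1 | intermediate
10 | (4S)-3-methyl-4-(3-methylbut-2-en-1-yl)cyclohex-2-en-1-one | O=C1C=C(C)[C@H](CC=C(C)C)CC1 | intermediate
11 | 1-bromo-3-methylbut-2-ene | CC(C)=CCBr | starting material
12 | lithium cross-conjugated dienolate of 10, O–C1=C6 (not isolated) | [Li]OC1=CC[C@@H](CC=C(C)C)C(C)=C1 | intermediate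
13 | (4R,6RS)-3-methyl-4,6-bis(3-methylbut-2-en-1-yl)cyclohex-2-en-1-one | O=C1C=C(C)[C@H](CC=C(C)C)CC1CC=C(C)C | intermediate
14 | {[(4R,6RS)-3,3-dimethyl-4,6-bis(3-methylbut-2-en-1-yl)cyclohex-1-en-1-yl]oxy}trimethylsilane | C[Si](C)(C)OC1=CC(C)(C)[C@H](CC=C(C)C)CC1CC=C(C)C | intermediate
15 | propanedioic acid | OC(=O)CC(=O)O | starting material
16 | propanedioyl dichloride | ClC(=O)CC(Cl)=O | intermediate
17 | (1R,5S,7R)-4-hydroxy-8,8-dimethyl-5,7-bis(3-methylbut-2-en-1-yl)bicyclo[3.3.1]non-3-ene-2,9-dione | O=C1C=C(O)[C@]2(CC=C(C)C)C[C@@H](CC=C(C)C)C(C)(C)[C@H]1C2=O | intermediate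
18 | triethyl[(2-methylbut-3-en-2-yl)oxy]silane | C=CC(C)(C)O[Si](CC)(CC)CC | intermediate
19 | 9-{3-methyl-3-[(triethylsilyl)oxy]butyl}-9-borabicyclo[3.3.1]nonane (not isolated) | CC[Si](CC)(CC)OC(C)(C)CCB1C2CCCC1CCC2 | intermediate
20 | 3-methyl-3-[(triethylsilyl)oxy]butan-1-ol | CC[Si](CC)(CC)OC(C)(C)CCO | intermediate
21 | 3-methyl-3-[(triethylsilyl)oxy]butanal | CC[Si](CC)(CC)OC(C)(C)CC=O | intermediate
22 | 3-{3-methyl-3-[(triethylsilyl)oxy]butylidene} derivative of the 2,4,9-trione form of 17, ring stereocentres as in 17 (not isolated) | O=C1C(=CCC(C)(C)O[Si](CC)(CC)CC)C(=O)[C@]2(CC=C(C)C)C[C@@H](CC=C(C)C)C(C)(C)[C@H]1C2=O | intermediate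
23 | (1R,5S,7R)-4-hydroxy-8,8-dimethyl-5,7-bis(3-methylbut-2-en-1-yl)-3-{3-methyl-3-[(triethylsilyl)oxy]butyl}bicyclo[3.3.1]non-3-ene-2,9-dione | O=C1C(CCC(C)(C)O[Si](CC)(CC)CC)=C(O)[C@]2(CC=C(C)C)C[C@@H](CC=C(C)C)C(C)(C)[C@H]1C2=O | intermediate
24 | (1R,5S,7R)-4-methoxy-8,8-dimethyl-5,7-bis(3-methylbut-2-en-1-yl)-3-{3-methyl-3-[(triethylsilyl)oxy]butyl}bicyclo[3.3.1]non-3-ene-2,9-dione | O=C1C(CCC(C)(C)O[Si](CC)(CC)CC)=C(OC)[C@]2(CC=C(C)C)C[C@@H](CC=C(C)C)C(C)(C)[C@H]1C2=O | intermediate
25 | (2E)-2-methylbut-2-enoic acid | C/C=C(\C)C(=O)O | starting material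
26 | (2R)-2-methylbutanoic acid | CC[C@@H](C)C(=O)O | intermediate
27 | S-ethyl (2R)-2-methylbutanethioate | CC[C@@H](C)C(=O)SCC | intermediate
28 | C1-lithio derivative of 24, cage configuration retained (not isolated) | [Li][C@]12C(=O)C(CCC(C)(C)O[Si](CC)(CC)CC)=C(OC)[C@](CC=C(C)C)(C[C@@H](CC=C(C)C)C1(C)C)C2=O | intermediate
29 | C1-chlorozincio derivative of 24, cage configuration retained (not isolated) | Cl[Zn][C@]12C(=O)C(CCC(C)(C)O[Si](CC)(CC)CC)=C(OC)[C@](CC=C(C)C)(C[C@@H](CC=C(C)C)C1(C)C)C2=O | intermediate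
30 | (1S,5S,7R)-4-methoxy-8,8-dimethyl-1-[(2R)-2-methylbutanoyl]-5,7-bis(3-methylbut-2-en-1-yl)-3-{3-methyl-3-[(triethylsilyl)oxy]butyl}bicyclo[3.3.1]non-3-ene-2,9-dione | CC[C@@H](C)C(=O)[C@]12C(=O)C(CCC(C)(C)O[Si](CC)(CC)CC)=C(OC)[C@](CC=C(C)C)(C[C@@H](CC=C(C)C)C1(C)C)C2=O | intermediate
31 | lithium C4-enolate of demethylated 30, triethylsilyl ether intact (not isolated) | CC[C@@H](C)C(=O)[C@]12C(=O)C(CCC(C)(C)O[Si](CC)(CC)CC)=C(O[Li])[C@](CC=C(C)C)(C[C@@H](CC=C(C)C)C1(C)C)C2=O | intermediate
32 | (1S,5S,7R)-4-hydroxy-3-(3-hydroxy-3-methylbutyl)-8,8-dimethyl-1-[(2R)-2-methylbutanoyl]-5,7-bis(3-methylbut-2-en-1-yl)bicyclo[3.3.1]non-3-ene-2,9-dione | CC[C@@H](C)C(=O)[C@]12C(=O)C(CCC(C)(C)O)=C(O)[C@](CC=C(C)C)(C[C@@H](CC=C(C)C)C1(C)C)C2=O | target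

## Step count and risks

Total step count: 16. Longest linear sequence: 10 (steps 1, 2, 3, 4, 5, 7, 11, 12, 15, 16). Fragment B (steps 8–10), fragment C (steps 13–14) and the acid chloride (step 6) are made in parallel.

**Step 7 (Effenberger annulation).** It must acylate the neopentyl C1 and create the quaternary C5 in one operation, and such annulations are usually low-yielding. Fallback: add the C5 prenyl group after the annulation. It sets out from 10. Copper-catalysed MeMgBr addition with Me3SiCl trapping gives {[(4S)-3,3-dimethyl-4-(3-methylbut-2-en-1-yl)cyclohex-1-en-1-yl]oxy}trimethylsilane F1. Annulation with 16, now forming only tertiary bridgeheads, gives (1R,5S,7R)-4-hydroxy-8,8-dimethyl-7-(3-methylbut-2-en-1-yl)bicyclo[3.3.1]non-3-ene-2,9-dione F2. Me3SiCHN2 and separation give (1R,5S,7R)-2-methoxy-8,8-dimethyl-7-(3-methylbut-2-en-1-yl)bicyclo[3.3.1]non-2-ene-4,9-dione F3, in which C5–H is the bridgehead flanked by two carbonyls. LiN(i-Pr)2 and then 11 prenylate that bridgehead with retention (a bridgehead lithiation–alkylation of a type used on closely related cores) to give (1R,5S,7R)-2-methoxy-8,8-dimethyl-5,7-bis(3-methylbut-2-en-1-yl)bicyclo[3.3.1]non-2-ene-4,9-dione F4. LiOH in aqueous dioxane at 90 °C removes the methyl group and the route is rejoined at 17.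

**Step 11 (reductive alkylation).** The Knoevenagel stage may be slow on the hindered dione, and the β-silyloxy aldehyde may eliminate under amine catalysis. Fallback: install the chain by cross-coupling. It sets out from 17. Me3SiCHN2 and separation give (1R,5S,7R)-4-methoxy-8,8-dimethyl-5,7-bis(3-methylbut-2-en-1-yl)bicyclo[3.3.1]non-3-ene-2,9-dione F5. I2 with (NH4)2Ce(NO3)6 in MeCN iodinates the vinylic C3 to give (1S,5S,7R)-3-iodo-4-methoxy-8,8-dimethyl-5,7-bis(3-methylbut-2-en-1-yl)bicyclo[3.3.1]non-3-ene-2,9-dione F6. B-alkyl Suzuki–Miyaura coupling with borane 19, generated from 18 and 9-BBN as in step 9 (PdCl2(dppf), AsPh3, Cs2CO3, DMF/THF/H2O, rt → 50 °C), gives 24 directly, where the route is rejoined.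

**Step 15 (proposed bridgehead zincation and palladium-catalysed acylation).** Transmetalation of the hindered, electron-poor tertiary zinc reagent may be too slow, or protonation may win. Fallback with known chemistry: stoichiometric acylation of the bridgehead lithium compound. It sets out from 24. Acid 26 is converted with oxalyl chloride (catalytic DMF, CH2Cl2, 0 °C) into (2R)-2-methylbutanoyl chloride F7. Compound 24 is lithiated as in step 15 to 28, and this solution is added at −78 °C to F7 (inverse addition to suppress ketene formation and racemisation). This gives 30, where the route is rejoined.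

## Further compounds

F1 | step 7 | {[(4S)-3,3-dimethyl-4-(3-methylbut-2-en-1-yl)cyclohex-1-en-1-yl]oxy}trimethylsilane | C[Si](C)(C)OC1=CC(C)(C)[C@H](CC=C(C)C)CC1
F2 | step 7 | (1R,5S,7R)-4-hydroxy-8,8-dimethyl-7-(3-methylbut-2-en-1-yl)bicyclo[3.3.1]non-3-ene-2,9-dione | O=C1C=C(O)[C@@H]2C[C@@H](CC=C(C)C)C(C)(C)[C@H]1C2=O
F3 | step 7 | (1R,5S,7R)-2-methoxy-8,8-dimethyl-7-(3-methylbut-2-en-1-yl)bicyclo[3.3.1]non-2-ene-4,9-dione | COC1=CC(=O)[C@@H]2C[C@@H](CC=C(C)C)C(C)(C)[C@H]1C2=O
F4 | step 7 | (1R,5S,7R)-2-methoxy-8,8-dimethyl-5,7-bis(3-methylbut-2-en-1-yl)bicyclo[3.3.1]non-2-ene-4,9-dione | COC1=CC(=O)[C@]2(CC=C(C)C)C[C@@H](CC=C(C)C)C(C)(C)[C@H]1C2=O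
F5 | step 11 | (1R,5S,7R)-4-methoxy-8,8-dimethyl-5,7-bis(3-methylbut-2-en-1-yl)bicyclo[3.3.1]non-3-ene-2,9-dione | O=C1C=C(OC)[C@]2(CC=C(C)C)C[C@@H](CC=C(C)C)C(C)(C)[C@H]1C2=O
F6 | step 11 | (1S,5S,7R)-3-iodo-4-methoxy-8,8-dimethyl-5,7-bis(3-methylbut-2-en-1-yl)bicyclo[3.3.1]non-3-ene-2,9-dione | O=C1C(I)=C(OC)[C@]2(CC=C(C)C)C[C@@H](CC=C(C)C)C(C)(C)[C@H]1C2=O
F7 | step 15 | (2R)-2-methylbutanoyl chloride | CC[C@@H](C)C(Cl)=O
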